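Ring A (C1 O-aryl, C2 OMe, C3 Br, C4 H, C5 Br, C6 Br) is delivered as cyclohexane-1,3-dione. C6–Br is meta to the C2 oxygen and cannot be installed by electrophilic bromination, whereas C3 and C5 are ortho and para to it. One dione carbonyl is therefore turned into the C6 vinyl bromide while the ring is still partly saturated, and the other becomes the C2 oxygen. The precursor is the 3-bromo-2-aryloxycyclohex-2-enone 9, which already carries the benzyl-protected, dibrominated ring B on the C1 oxygen. In one operation bromine oxidises 9 to the phenol and sets C3–Br and C5–Br; O-methylation and debenzylation then give the target.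

Key step: step 6

Remark: ring A atoms are numbered as in the target throughout; dione 8 is drawn as its enol, and its two carbonyl carbons are equivalent, so either may become the vinyl bromide.

Step 1
Reactants: 1 3,5-dibromosalicylaldehyde; 2 benzyl bromide
Product: 3 2-(benzyloxy)-3,5-dibromobenzaldehyde
Conditions: K2CO3, DMF, 60 °C
Reagents that add atoms: none
Why: Williamson ether synthesis; the acidic phenol is deprotonated by K2CO3 and O-benzylated by SN2 displacement, while the aldehyde and aryl bromides are inert.

Step 2
Reactants: 3 2-(benzyloxy)-3,5-dibromobenzaldehyde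
Product: 5 2-(benzyloxy)-3,5-dibromophenol, via aryl formate 4 (not isolated)
Conditions: mCPBA, CH2Cl2, 23 → 40 °C; then Et3N, MeOH, 23 °C
Reagents that add atoms: 3-chloroperoxybenzoic acid, O=C(OO)c1cccc(Cl)c1
Why: Baeyer–Villiger oxidation; the ortho-benzyloxy group should favour aryl over hydride migration in the Criegee adduct, and the resulting formate is methanolysed under mild base that leaves the benzyl ether alone.

Step 3
Reactants: 6 cyclohexane-1,3-dione
Product: 7 2-diazocyclohexane-1,3-dione
Conditions: 4-acetamidobenzenesulfonyl azide, Et3N, MeCN, 0 → 23 °C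
Reagents that add atoms: 4-acetamidobenzenesulfonyl azide, CC(=O)Nc1ccc(cc1)S(=O)(=O)N=[N+]=[N-]
Why: Regitz diazo transfer; the enolate of the dione attacks the terminal azide nitrogen and the adduct collapses to the diazo dione and the sulfonamide.

Step 4
Reactants: 5 2-(benzyloxy)-3,5-dibromophenol; 7 2-diazocyclohexane-1,3-dione
Product: 8 2-[2-(benzyloxy)-3,5-dibromophenoxy]-3-hydroxycyclohex-2-en-1-one (enol of the 2-aryloxy-1,3-dione)
Conditions: Rh2(OAc)4 (1 mol %), ClCH2CH2Cl, 80 °C, slow addition of 7 (1.5 equiv)
Reagents that add atoms: none
Why: Rhodium carbenoid O–H insertion; the electrophilic acceptor/acceptor carbenoid is captured by the phenol oxygen and proton transfer in the oxonium ylide gives the 2-aryloxy dione, slow addition keeping carbene dimerisation low.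

Step 5
Reactants: 8 2-[2-(benzyloxy)-3,5-dibromophenoxy]-3-hydroxycyclohex-2-en-1-one
Product: 9 2-[2-(benzyloxy)-3,5-dibromophenoxy]-3-bromocyclohex-2-en-1-one
Conditions: Ph3PBr2, Et3N, MeCN, 0 → 23 °C
Reagents that add atoms: dibromotriphenylphosphorane, BrP(Br)(c1ccccc1)(c1ccccc1)c1ccccc1
Why: Deoxybromination of an enolised cyclic 1,3-dione; the enol oxygen is activated as an oxyphosphonium vinylogous ester and bromide substitutes by addition–elimination, giving the future C6–Br under acid-free conditions.

Step 6
Reactants: 9 2-[2-(benzyloxy)-3,5-dibromophenoxy]-3-bromocyclohex-2-en-1-one; 10 bromine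
Product: 13 2-[2-(benzyloxy)-3,5-dibromophenoxy]-3,4,6-tribromophenol, via alpha-prime-bromo enone 11 (not isolated), via 3-bromo-2-aryloxyphenol 12 (not isolated)
Conditions: Br2 (3.1 equiv), AcOH, 20 °C, dark; then NaOAc, 50 °C
Reagents that add atoms: none
Why: Hydrogen bromide from the first turnover catalyses enolisation of 9 toward C3, the only alpha carbon bearing hydrogen because C1 is fully substituted, and bromine gives alpha-prime-bromo enone 11; enolisation through C5 and loss of hydrogen bromide across C3–C4 (or direct dehydrobromination to the cross-conjugated dienone and tautomerisation) gives phenol 12, which is then brominated ortho (C3) and para (C5) to the new C2 hydroxyl. The closest known reaction type is the halogenative aromatisation of cyclohex-2-enones and cyclohexane-1,3-dione derivatives to halophenols with bromine in acetic acid. No ring is closed and no stereocentre is created, the stereocentre of 11 being transient. Site selectivity for three bromines is needed: C6–Br is already in place as the vinyl bromide, C3 is the former alpha-prime carbon and ortho to the hydroxyl, C5 is the only remaining activated position, and other orders of bromination and elimination converge on the same tribromophenol. The last ring A hydrogen (C4) lies meta to the hydroxyl between two bromines, and ring B offers only two positions meta to its benzyloxy group on a ring already carrying two bromines, so 3.1 equivalents of bromine should stop at 13. NaOAc neutralises the hydrogen bromide before warming so that the benzyl ether survives, and light is excluded to avoid benzylic bromination.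

Step 7
Reactants: 13 2-[2-(benzyloxy)-3,5-dibromophenoxy]-3,4,6-tribromophenol
Product: 14 1-(benzyloxy)-2,4-dibromo-6-(2,3,5-tribromo-6-methoxyphenoxy)benzene
Conditions: MeI, K2CO3, DMF, 23 °C
Reagents that add atoms: iodomethane, CI
Why: Williamson O-methylation of the only free phenol; the hindered but acidic tribromophenoxide should react cleanly with the small electrophile.

Step 8
Reactants: 14 1-(benzyloxy)-2,4-dibromo-6-(2,3,5-tribromo-6-methoxyphenoxy)benzene
Product: 15 2,4-dibromo-6-(2,3,5-tribromo-6-methoxyphenoxy)phenol
Conditions: BCl3, pentamethylbenzene, CH2Cl2, −78 °C; then H2O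
Reagents that add atoms: none
Why: Lewis-acid debenzylation; BCl3 ionises the benzyl ether at low temperature and pentamethylbenzene traps the benzyl cation by Friedel–Crafts alkylation, while the aryl methyl ether, the diaryl ether and the aryl bromides should be untouched at −78 °C.

Compound list
1 | 3,5-dibromosalicylaldehyde | O=Cc1cc(Br)cc(Br)c1O | starting material
2 | benzyl bromide | BrCc1ccccc1 | starting material
3 | 2-(benzyloxy)-3,5-dibromobenzaldehyde | O=Cc1cc(Br)cc(Br)c1OCc1ccccc1 | intermediate
4 | 2-(benzyloxy)-3,5-dibromophenyl formate | O=COc1cc(Br)cc(Br)c1OCc1ccccc1 | intermediate (not isolated)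
5 | 2-(benzyloxy)-3,5-dibromophenol | Oc1cc(Br)cc(Br)c1OCc1ccccc1 | intermediate
6 | cyclohexane-1,3-dione | O=C1CCCC(=O)C1 | starting material
7 | 2-diazocyclohexane-1,3-dione | [N-]=[N+]=C1C(=O)CCCC1=O | intermediate
8 | 2-[2-(benzyloxy)-3,5-dibromophenoxy]-3-hydroxycyclohex-2-en-1-one (enol of the 2-aryloxy-1,3-dione) | O=C1CCCC(O)=C1Oc1cc(Br)cc(Br)c1OCc1ccccc1 | intermediate
9 | 2-[2-(benzyloxy)-3,5-dibromophenoxy]-3-bromocyclohex-2-en-1-one | O=C1CCCC(Br)=C1Oc1cc(Br)cc(Br)c1OCc1ccccc1 | intermediate
10 | bromine | BrBr | starting material
11 | 2-[2-(benzyloxy)-3,5-dibromophenoxy]-3,6-dibromocyclohex-2-en-1-one (racemic) | O=C1C(Br)CCC(Br)=C1Oc1cc(Br)cc(Br)c1OCc1ccccc1 | intermediate (not isolated)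
12 | 2-[2-(benzyloxy)-3,5-dibromophenoxy]-3-bromophenol | Oc1cccc(Br)c1Oc1cc(Br)cc(Br)c1OCc1ccccc1 | intermediate (not isolated)
13 | 2-[2-(benzyloxy)-3,5-dibromophenoxy]-3,4,6-tribromophenol | Oc1c(Br)cc(Br)c(Br)c1Oc1cc(Br)cc(Br)c1OCc1ccccc1 | intermediate
14 | 1-(benzyloxy)-2,4-dibromo-6-(2,3,5-tribromo-6-methoxyphenoxy)benzene | COc1c(Br)cc(Br)c(Br)c1Oc1cc(Br)cc(Br)c1OCc1ccccc1 | intermediate
15 | 2,4-dibromo-6-(2,3,5-tribromo-6-methoxyphenoxy)phenol | COc1c(Br)cc(Br)c(Br)c1Oc1cc(Br)cc(Br)c1O | target

Total step count: 8. Longest linear sequence: 7 steps (1 → 3 → 5 → 8 → 9 → 13 → 14 → 15; steps 1, 2, 4, 5, 6, 7, 8).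

Steps most likely to fail

Step 6. The sequence may stall at partly brominated, non-aromatic stages, run on past three bromines, or lose the benzyl group to hydrogen bromide before the buffer is added. The fallback separates dehydrogenation from bromination and sets out from 9. Deprotonation at C3 with LiN(SiMe3)2 in THF at −78 °C and trapping with PhSeBr should give 2-[2-(benzyloxy)-3,5-dibromophenoxy]-3-bromo-6-(phenylselanyl)cyclohex-2-en-1-one F1. Oxidation with H2O2 and pyridine in CH2Cl2 at 0 → 23 °C gives the corresponding selenoxide F2, which is not isolated; it undergoes syn-elimination to the cross-conjugated dienone and tautomerises to phenol 12, now isolated. N-bromosuccinimide (2.05 equiv) in MeCN at 0 °C then brominates ortho and para to the hydroxyl, and the route is rejoined at 13.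

Step 4. The carbenoid may be diverted into Wolff rearrangement, into addition to the arene rings, or into ylide formation at the benzyl ether oxygen. The fallback builds the dione ring on the phenol and sets out from 5. Alkylation with ethyl 6-bromo-5-oxohexanoate (CCOC(=O)CCCC(=O)CBr; K2CO3, acetone, 56 °C) should give ethyl 6-[2-(benzyloxy)-3,5-dibromophenoxy]-5-oxohexanoate F3. KOtBu in THF at 0 → 23 °C then closes the six-membered ring by intramolecular Claisen condensation of the aryloxy-bearing ketone alpha carbon onto the ester, the only productive ring size, and acidic work-up returns the route to 8.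

Step 8. The Lewis acid may also cleave the crowded ring A methyl ether, or debenzylation may be incomplete at low temperature. The fallback removes the benzyl group oxidatively and sets out from 14. N-bromosuccinimide under visible light in PhCF3 at 23 °C should brominate the benzylic position to give 1-[bromo(phenyl)methoxy]-2,4-dibromo-6-(2,3,5-tribromo-6-methoxyphenoxy)benzene F4, which is not isolated. Addition of water hydrolyses it to benzaldehyde and the target, so the route is rejoined at 15; the liberated phenol has no open ortho or para position and should not be brominated further.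

Further compounds
F1 | step 6 | 2-[2-(benzyloxy)-3,5-dibromophenoxy]-3-bromo-6-(phenylselanyl)cyclohex-2-en-1-one (racemic) | O=C1C([Se]c2ccccc2)CCC(Br)=C1Oc1cc(Br)cc(Br)c1OCc1ccccc1
F2 | step 6 | 2-[2-(benzyloxy)-3,5-dibromophenoxy]-3-bromo-6-(phenylseleninyl)cyclohex-2-en-1-one (mixture of stereoisomers) | O=C1C([Se](=O)c2ccccc2)CCC(Br)=C1Oc1cc(Br)cc(Br)c1OCc1ccccc1
F3 | step 4 | ethyl 6-[2-(benzyloxy)-3,5-dibromophenoxy]-5-oxohexanoate | CCOC(=O)CCCC(=O)COc1cc(Br)cc(Br)c1OCc1ccccc1
F4 | step 8 | 1-[bromo(phenyl)methoxy]-2,4-dibromo-6-(2,3,5-tribromo-6-methoxyphenoxy)benzene (racemic) | COc1c(Br)cc(Br)c(Br)c1Oc1cc(Br)cc(Br)c1OC(Br)c1ccccc1
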